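**Plan**

- The target is a cis-2,3-dimethylchroman-4-one whose benzene ring (C4a, C5, C6, C7, C8, C8a) is hexasubstituted: oxygens at C5 (OH), C7 (OMe) and C8a (O1) alternate with carbon groups at C4a (the C4 ketone), C6 (octanoic acid chain) and C8 (prenyl). This alternation lets C5 come from a ketene carbonyl and C7 and C8a from the oxygen-bearing carbons of two ynol ethers.
- Retrosynthesis: tie the acid to C5-OH as a dihydrocoumarin lactone; cut O1-C2 (oxa-Michael of the C8a phenol onto a tigloyl ketone); cut C4-C3 (alkenyl addition to a C4a aldehyde) and C4a-C4 (ortho-formylation); cut the arene at C5-C4a and C8a-C8 into a cyclobutenone (C5 to C8) and (triisopropylsilyloxy)ethyne (C4a, C8a); cut the cyclobutenone into a ketene and 1-methoxy-5-methylhex-4-en-1-yne.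
- Forward order: side chain and cyclobutenone (steps 1-7), benzene ring (step 9), lactone ring (step 11), chromanone ring (step 15), lactone opened last (step 16).
- Stereochemistry: the side-chain centre comes from alkaloid-catalysed methanolysis of 3-pentylglutaric anhydride (step 4); C2 (S) and C3 (R) are set together in the quinidine-catalysed cis-selective oxa-Michael closure (step 15).

Key step: step 9

**Assumptions**

- Sense of induction: (DHQD)2AQN (hydroquinidine anthraquinone-1,4-diyl diether) is taken to give the (S)-hemiester 8 and quinidine the (2S,3R)-chromanone, by analogy with closely related substrates; if either sense is reversed, the pseudoenantiomeric alkaloid ((DHQ)2AQN, quinine) is used.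
- The side-chain centre is (S) in 8 and (R) from 9 onward only because the CIP priorities change; no inversion occurs.
- Ring positions of all arene intermediates are given in chromanone numbering (O1, C2, C3, C4, C4a, C5-C8, C8a).
- Metal alkoxides, phenoxides and carboxylates that are only protonated on work-up are not numbered.

**Route**

Step 1
Reactants: 1 hexanal; 2 diethyl malonate (2 equiv)
Product: 4 tetraethyl 2-pentylpropane-1,1,3,3-tetracarboxylate, via diethyl 2-hexylidenemalonate 3 (not isolated)
Conditions: piperidine (10 mol%), AcOH (10 mol%), EtOH, rt then 70 °C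
Reagents that add atoms: none
Why: Knoevenagel condensation gives alkylidenemalonate 3, which takes up a second malonate by Michael addition under the same amine catalysis, the usual outcome for aliphatic aldehydes with two equivalents of malonate; no stereocentre is formed.

Step 2
Reactants: 4 tetraethyl 2-pentylpropane-1,1,3,3-tetracarboxylate
Product: 6 3-pentylpentanedioic acid, via 2-pentylpropane-1,1,3,3-tetracarboxylic acid 5 (not isolated)
Conditions: 6 M HCl, reflux
Reagents that add atoms: water, O
Why: Acid hydrolysis of the four esters to 5 and thermal decarboxylation of both malonic acid units (malonic ester synthesis) should leave the symmetrical 3-substituted glutaric acid.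

Step 3
Reactants: 6 3-pentylpentanedioic acid
Product: 7 4-pentyloxane-2,6-dione (3-pentylglutaric anhydride)
Conditions: Ac2O, reflux; distil
Reagents that add atoms: none
Why: Cyclodehydration of a 1,5-diacid with acetic anhydride gives the six-membered anhydride, which is achiral with two enantiotopic carbonyl groups.

Step 4
Reactants: 7 4-pentyloxane-2,6-dione
Product: 8 (3S)-3-(2-methoxy-2-oxoethyl)octanoic acid
Conditions: MeOH (10 equiv), (DHQD)2AQN (10 mol%), Et2O, -40 °C
Reagents that add atoms: methanol, CO
Why: Cinchona alkaloid-catalysed enantioselective methanolysis (desymmetrisation of a prochiral cyclic anhydride): the quinuclidine activates methanol within the chiral pocket, one enantiotopic carbonyl is attacked and the side-chain stereocentre is set; the enantiomeric purity can be raised by crystallising an amine salt of 8.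

Step 5
Reactants: 8 (3S)-3-(2-methoxy-2-oxoethyl)octanoic acid
Product: 9 methyl (3R)-3-(2-chloro-2-oxoethyl)octanoate
Conditions: (COCl)2 (1.3 equiv), DMF (cat.), CH2Cl2, 0 °C to rt; concentrate
Reagents that add atoms: oxalyl chloride, ClC(=O)C(=O)Cl
Why: Acid chloride formation with oxalyl chloride under Vilsmeier catalysis; the methyl ester is inert and the stereocentre, β to both carbonyls, cannot epimerise.

Step 6
Reactants: 10 2-chloro-1,1-dimethoxyethane (chloroacetaldehyde dimethyl acetal); 11 1-bromo-3-methylbut-2-ene (prenyl bromide)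
Product: 13 1-methoxy-5-methylhex-4-en-1-yne, via sodium methoxyethynide 12 (not isolated)
Conditions: NaNH2 (3.0 equiv), liq. NH3, -33 °C; then 11, -33 °C to rt
Reagents that add atoms: none
Why: Amide-induced elimination of methanol and hydrogen chloride from the chloroacetal gives alkoxyethynide 12 (the standard preparation of 1-alkoxyalkynes), which is alkylated at carbon by the primary allylic bromide in an SN2 reaction; with exactly three equivalents of NaNH2 no free amide remains to isomerise the skipped enyne.

Step 7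
Reactants: 9 methyl (3R)-3-(2-chloro-2-oxoethyl)octanoate; 13 1-methoxy-5-methylhex-4-en-1-yne
Product: 15 methyl (3R)-3-[(1RS)-2-methoxy-3-(3-methylbut-2-enyl)-4-oxocyclobut-2-enyl]octanoate, via ketene 14 (not isolated)
Conditions: 13 (1.5 equiv), Et3N (1.5 equiv), CH2Cl2, rt, slow addition of 9
Reagents that add atoms: none
Why: Dehydrochlorination gives aldoketene 14, which is trapped in a thermal [2+2] cycloaddition by the excess ynol ether; the nucleophilic prenyl-bearing alkyne carbon bonds to the ketene carbonyl carbon, which places prenyl at C2 and methoxy at C3 of the cyclobutenone, and the new ring stereocentre forms as a mixture that is erased in step 9.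

Step 8
Reactants: 16 acetylene
Product: 19 (triisopropylsilyloxy)ethyne, via lithium acetylide 17 (not isolated), via lithium ethynolate 18 (not isolated)
Conditions: acetylene-saturated THF, n-BuLi (1.0 equiv), -78 °C; t-BuOOLi (1.0 equiv, from t-BuOOH and LiN(SiMe3)2, THF, -78 °C), -78 to -20 °C; TIPSOTf (1.1 equiv), -78 °C
Reagents that add atoms: lithium tert-butyl peroxide, CC(C)(C)O[O-].[Li+]; triisopropylsilyl trifluoromethanesulfonate, CC(C)[Si](C(C)C)(C(C)C)OS(=O)(=O)C(F)(F)F
Why: Oxidation of a lithium acetylide to the lithium ynolate by lithium tert-butyl peroxide followed by O-silylation with a bulky silyl triflate is the established route to 1-siloxyalkynes; applied to monolithium acetylide it should work if the acetylide is kept cold under excess acetylene (no dilithiation) and no strong base is left at the silylation stage.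

Step 9
Reactants: 15 methyl (3R)-3-[(1RS)-2-methoxy-3-(3-methylbut-2-enyl)-4-oxocyclobut-2-enyl]octanoate; 19 (triisopropylsilyloxy)ethyne
Product: 24 methyl (3R)-3-[2-hydroxy-6-methoxy-5-(3-methylbut-2-enyl)-4-(triisopropylsilyloxy)phenyl]octanoate, via vinylketene 20 (not isolated), via vinylcyclobutenone 21 (not isolated), via dienylketene 22 (not isolated), via cyclohexadienone 23 (not isolated)
Conditions: 15 and 19 in equimolar amounts, toluene, 110 °C, sealed tube
Reagents that add atoms: none
Why: Thermal 4π electrocyclic opening of 15 gives vinylketene 20, whose ketene carbon is attacked by the nucleophilic CH carbon of 19 in a [2+2] cycloaddition that forms C5-C4a and C8a-C8 and gives vinylcyclobutenone 21; a second 4π opening gives dienylketene 22, and 6π electrocyclic closure between the ketene carbon and the chain-bearing terminus gives cyclohexadienone 23, which enolises to phenol 24, so that one molecule of 15 and one of 19 combine with no loss of atoms. This is the Danheiser benzannulation of a cyclobutenone with a siloxyalkyne, and alkoxy-substituted cyclobutenones are established vinylketene sources (as in squarate-derived systems). The only ring closed is the benzene ring, by 6π electrocyclisation followed by tautomerisation. No stereocentre is created: the ring centre of 15 and the quaternary centre of 21 are erased, and the side-chain centre, β to the ketene, is not enolisable. The selectivity needed is the orientation of the ketene-alkyne [2+2], which the polarisation of the ynol ether (carbon β to oxygen nucleophilic) and the electrophilic ketene carbon should secure. Outward rotation of the C4 alkyl group in the first opening avoids a 1,5-hydrogen shift, and because 20 forms slowly and reversibly its stationary concentration stays low, so the strongly nucleophilic alkyne should intercept it before the hindered product phenol is acylated.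

Step 10
Reactants: 24 methyl (3R)-3-[2-hydroxy-6-methoxy-5-(3-methylbut-2-enyl)-4-(triisopropylsilyloxy)phenyl]octanoate
Product: 25 methyl (3R)-3-[3-formyl-2-hydroxy-6-methoxy-5-(3-methylbut-2-enyl)-4-(triisopropylsilyloxy)phenyl]octanoate
Conditions: MgCl2 (2 equiv), Et3N (4 equiv), (CH2O)n (6 equiv), MeCN, 80 °C; aq. HCl work-up
Reagents that add atoms: paraformaldehyde (as formaldehyde), C=O
Why: Magnesium phenoxide-directed ortho-formylation (Casnati–Skattebøl reaction): the C5 phenoxide delivers formaldehyde to C4a, its only free ortho position, and hydride transfer to a second formaldehyde gives the aldehyde; the phenoxide does not lactonise here because aryl ester plus methoxide lies on the side of phenoxide plus methyl ester.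

Step 11
Reactants: 25 methyl (3R)-3-[3-formyl-2-hydroxy-6-methoxy-5-(3-methylbut-2-enyl)-4-(triisopropylsilyloxy)phenyl]octanoate
Product: 26 (4R)-5-methoxy-6-(3-methylbut-2-enyl)-2-oxo-4-pentyl-7-(triisopropylsilyloxy)-3,4-dihydro-2H-chromene-8-carbaldehyde
Conditions: PPTS (0.2 equiv), toluene, 90 °C, 5 Å molecular sieves
Reagents that add atoms: none
Why: Acid-catalysed intramolecular transesterification to the six-membered aryl lactone (dihydrocoumarin), helped by the two ortho substituents and the branched benzylic carbon and driven by trapping of methanol; it masks C5-OH and the acid in one ring and does not touch the benzylic centre.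

Step 12
Reactants: 26 (4R)-5-methoxy-6-(3-methylbut-2-enyl)-2-oxo-4-pentyl-7-(triisopropylsilyloxy)-3,4-dihydro-2H-chromene-8-carbaldehyde; 27 (E)-2-bromobut-2-ene
Product: 28 (4R)-8-[(1RS,2E)-1-hydroxy-2-methylbut-2-enyl]-5-methoxy-6-(3-methylbut-2-enyl)-4-pentyl-7-(triisopropylsilyloxy)-3,4-dihydro-2H-chromen-2-one
Conditions: 27 (3 equiv), CrCl2 (6 equiv), NiCl2 (2 mol%), DMF, rt
Reagents that add atoms: none
Why: Nozaki–Hiyama–Kishi coupling: zerovalent nickel inserts into the alkenyl bromide, the alkenyl group passes to trivalent chromium and adds to the aldehyde only (lactone, silyl ether and prenyl group are inert) with retention of the (E) geometry; the carbinol centre forms as a mixture that is removed by oxidation in step 14.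

Step 13
Reactants: 28 (4R)-8-[(1RS,2E)-1-hydroxy-2-methylbut-2-enyl]-5-methoxy-6-(3-methylbut-2-enyl)-4-pentyl-7-(triisopropylsilyloxy)-3,4-dihydro-2H-chromen-2-one
Product: 29 (4R)-7-hydroxy-8-[(1RS,2E)-1-hydroxy-2-methylbut-2-enyl]-5-methoxy-6-(3-methylbut-2-enyl)-4-pentyl-3,4-dihydro-2H-chromen-2-one
Conditions: Bu4NF (1.2 equiv), AcOH (1.2 equiv), THF, 0 °C; used without storage
Reagents that add atoms: none
Why: Fluoride-induced cleavage of the aryl silyl ether, buffered with acetic acid so that the phenol stays protonated and the aryl lactone is not opened; the secondary alcohol is unaffected.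

Step 14
Reactants: 29 (4R)-7-hydroxy-8-[(1RS,2E)-1-hydroxy-2-methylbut-2-enyl]-5-methoxy-6-(3-methylbut-2-enyl)-4-pentyl-3,4-dihydro-2H-chromen-2-one
Product: 30 (4R)-7-hydroxy-5-methoxy-8-[(2E)-2-methylbut-2-enoyl]-6-(3-methylbut-2-enyl)-4-pentyl-3,4-dihydro-2H-chromen-2-one
Conditions: MnO2 (activated, 15 equiv), CH2Cl2, rt
Reagents that add atoms: none
Why: MnO2 oxidises the alcohol because it is both allylic and benzylic and should leave the phenol, lactone and alkenes alone; the neutral conditions give the o-hydroxyaryl enone without base-induced cyclisation.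

Step 15
Reactants: 30 (4R)-7-hydroxy-5-methoxy-8-[(2E)-2-methylbut-2-enoyl]-6-(3-methylbut-2-enyl)-4-pentyl-3,4-dihydro-2H-chromen-2-one
Product: 31 (4R,8S,9R)-5-methoxy-8,9-dimethyl-6-(3-methylbut-2-enyl)-4-pentyl-3,4,8,9-tetrahydro-2H,10H-pyrano[2,3-f]chromene-2,10-dione
Conditions: quinidine (15 mol%), chlorobenzene, 15 °C; stopped at full conversion
Reagents that add atoms: none
Why: Cinchona alkaloid-catalysed intramolecular oxa-Michael addition of an o-tigloylphenol (6-endo-trig closure of the chromanone ring): the quinuclidine nitrogen activates the phenol while the catalyst hydroxyl binds the enone, so C-O bond formation on one enone face sets C2 (S), and kinetic protonation of the enolate within the ion pair sets C3 (R), cis to the C2 methyl; C5-O is blocked in the lactone, so only C8a-OH can add.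

Step 16
Reactants: 31 (4R,8S,9R)-5-methoxy-8,9-dimethyl-6-(3-methylbut-2-enyl)-4-pentyl-3,4,8,9-tetrahydro-2H,10H-pyrano[2,3-f]chromene-2,10-dione
Product: 32 (3R)-3-[(2S,3R)-5-hydroxy-7-methoxy-2,3-dimethyl-8-(3-methylbut-2-enyl)-4-oxo-3,4-dihydro-2H-chromen-6-yl]octanoic acid
Conditions: LiOH (2.2 equiv), THF/H2O 3:1, 0 °C, 20 min; then 1 M HCl to pH 3-4 at 0 °C
Reagents that add atoms: lithium hydroxide, [Li+].[OH-]
Why: Saponification of the aryl lactone, activated by the ortho acyl group, should be much faster than removal of C3-H by hydroxide at 0 °C; once the ring is open the C5 phenoxide conjugated with C4=O protects C3 from enolisation, and cold acidification gives the acid with the chelated C5-OH.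

**Compound list**

1 | hexanal | CCCCCC=O | starting material
2 | diethyl malonate | CCOC(=O)CC(=O)OCC | starting material
3 | diethyl 2-hexylidenemalonate | CCCCCC=C(C(=O)OCC)C(=O)OCC | intermediate (not isolated)
4 | tetraethyl 2-pentylpropane-1,1,3,3-tetracarboxylate | CCCCCC(C(C(=O)OCC)C(=O)OCC)C(C(=O)OCC)C(=O)OCC | intermediate
5 | 2-pentylpropane-1,1,3,3-tetracarboxylic acid | CCCCCC(C(C(=O)O)C(=O)O)C(C(=O)O)C(=O)O | intermediate (not isolated)
6 | 3-pentylpentanedioic acid | CCCCCC(CC(=O)O)CC(=O)O | intermediate
7 | 4-pentyloxane-2,6-dione | CCCCCC1CC(=O)OC(=O)C1 | intermediate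
8 | (3S)-3-(2-methoxy-2-oxoethyl)octanoic acid | CCCCC[C@H](CC(=O)OC)CC(=O)O | intermediate
9 | methyl (3R)-3-(2-chloro-2-oxoethyl)octanoate | CCCCC[C@H](CC(=O)OC)CC(=O)Cl | intermediate
10 | 2-chloro-1,1-dimethoxyethane | COC(CCl)OC | starting material
11 | 1-bromo-3-methylbut-2-ene | CC(C)=CCBr | starting material
12 | sodium methoxyethynide | COC#[C-].[Na+] | intermediate (not isolated)
13 | 1-methoxy-5-methylhex-4-en-1-yne | COC#CCC=C(C)C | intermediate
14 | methyl (3R)-3-(2-oxoethenyl)octanoate | CCCCC[C@H](CC(=O)OC)C=C=O | intermediate (not isolated)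
15 | methyl (3R)-3-[(1RS)-2-methoxy-3-(3-methylbut-2-enyl)-4-oxocyclobut-2-enyl]octanoate | CCCCC[C@H](CC(=O)OC)C1C(=O)C(CC=C(C)C)=C1OC | intermediate
16 | acetylene | C#C | starting material
17 | lithium acetylide | [Li+].[C-]#C | intermediate (not isolated)
18 | lithium ethynolate | [Li+].[O-]C#C | intermediate (not isolated)
19 | (triisopropylsilyloxy)ethyne | C#CO[Si](C(C)C)(C(C)C)C(C)C | intermediate
20 | methyl (3R)-3-[2-methoxy-3-(3-methylbut-2-enyl)-4-oxobuta-1,3-dienyl]octanoate | CCCCC[C@H](CC(=O)OC)C=C(OC)C(CC=C(C)C)=C=O | intermediate (not isolated)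
21 | methyl (3R)-3-{2-methoxy-2-[1-(3-methylbut-2-enyl)-4-oxo-2-(triisopropylsilyloxy)cyclobut-2-enyl]ethenyl}octanoate | CCCCC[C@H](CC(=O)OC)C=C(OC)C1(CC=C(C)C)C(=O)C=C1O[Si](C(C)C)(C(C)C)C(C)C | intermediate (not isolated)
22 | methyl (3R)-3-[2-methoxy-3-(3-methylbut-2-enyl)-6-oxo-4-(triisopropylsilyloxy)hexa-1,3,5-trienyl]octanoate | CCCCC[C@H](CC(=O)OC)C=C(OC)C(CC=C(C)C)=C(O[Si](C(C)C)(C(C)C)C(C)C)C=C=O | intermediate (not isolated)
23 | methyl (3R)-3-[2-methoxy-3-(3-methylbut-2-enyl)-6-oxo-4-(triisopropylsilyloxy)cyclohexa-2,4-dienyl]octanoate | CCCCC[C@H](CC(=O)OC)C1C(=O)C=C(O[Si](C(C)C)(C(C)C)C(C)C)C(CC=C(C)C)=C1OC | intermediate (not isolated)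
24 | methyl (3R)-3-[2-hydroxy-6-methoxy-5-(3-methylbut-2-enyl)-4-(triisopropylsilyloxy)phenyl]octanoate | CCCCC[C@H](CC(=O)OC)c1c(O)cc(O[Si](C(C)C)(C(C)C)C(C)C)c(CC=C(C)C)c1OC | intermediate
25 | methyl (3R)-3-[3-formyl-2-hydroxy-6-methoxy-5-(3-methylbut-2-enyl)-4-(triisopropylsilyloxy)phenyl]octanoate | CCCCC[C@H](CC(=O)OC)c1c(O)c(C=O)c(O[Si](C(C)C)(C(C)C)C(C)C)c(CC=C(C)C)c1OC | intermediate
26 | (4R)-5-methoxy-6-(3-methylbut-2-enyl)-2-oxo-4-pentyl-7-(triisopropylsilyloxy)-3,4-dihydro-2H-chromene-8-carbaldehyde | CCCCC[C@@H]1CC(=O)Oc2c(C=O)c(O[Si](C(C)C)(C(C)C)C(C)C)c(CC=C(C)C)c(OC)c21 | intermediate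
27 | (E)-2-bromobut-2-ene | C/C=C(\C)Br | starting material
28 | (4R)-8-[(1RS,2E)-1-hydroxy-2-methylbut-2-enyl]-5-methoxy-6-(3-methylbut-2-enyl)-4-pentyl-7-(triisopropylsilyloxy)-3,4-dihydro-2H-chromen-2-one | CCCCC[C@@H]1CC(=O)Oc2c(C(O)/C(C)=C/C)c(O[Si](C(C)C)(C(C)C)C(C)C)c(CC=C(C)C)c(OC)c21 | intermediate
29 | (4R)-7-hydroxy-8-[(1RS,2E)-1-hydroxy-2-methylbut-2-enyl]-5-methoxy-6-(3-methylbut-2-enyl)-4-pentyl-3,4-dihydro-2H-chromen-2-one | CCCCC[C@@H]1CC(=O)Oc2c(C(O)/C(C)=C/C)c(O)c(CC=C(C)C)c(OC)c21 | intermediate
30 | (4R)-7-hydroxy-5-methoxy-8-[(2E)-2-methylbut-2-enoyl]-6-(3-methylbut-2-enyl)-4-pentyl-3,4-dihydro-2H-chromen-2-one | CCCCC[C@@H]1CC(=O)Oc2c(C(=O)/C(C)=C/C)c(O)c(CC=C(C)C)c(OC)c21 | intermediate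
31 | (4R,8S,9R)-5-methoxy-8,9-dimethyl-6-(3-methylbut-2-enyl)-4-pentyl-3,4,8,9-tetrahydro-2H,10H-pyrano[2,3-f]chromene-2,10-dione | CCCCC[C@@H]1CC(=O)Oc2c3c(c(CC=C(C)C)c(OC)c21)O[C@@H](C)[C@@H](C)C3=O | intermediate
32 | (3R)-3-[(2S,3R)-5-hydroxy-7-methoxy-2,3-dimethyl-8-(3-methylbut-2-enyl)-4-oxo-3,4-dihydro-2H-chromen-6-yl]octanoic acid | CCCCC[C@H](CC(=O)O)c1c(O)c2c(c(CC=C(C)C)c1OC)O[C@@H](C)[C@@H](C)C2=O | target

**Step count**

Total: 16 steps. Longest linear sequence: 14 steps (1-5, 7, 9-16, from hexanal).

**Steps most likely to fail**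

Step 8. Monolithium acetylide may disproportionate to the dilithio compound during the slow oxidation, and any base left at the silylation stage may deprotonate the product and start O-to-C silyl migration, so that little terminal siloxyalkyne is obtained. The fallback sets out from 15 and uses commercial 3,3-diethoxyprop-1-yne, for which the acetylide oxidation is routine (a substituted terminal alkyne with no second acidic hydrogen). Deprotonation with n-BuLi gives lithium 3,3-diethoxyprop-1-yn-1-ide F1, oxidation with t-BuOOLi gives lithium 3,3-diethoxyprop-1-yn-1-olate F2, and TIPSOTf gives 3,3-diethoxy-1-(triisopropylsilyloxy)prop-1-yne F3. Heating F3 with 15 as in step 9 should lead through 20, the acetal-bearing vinylcyclobutenone F4, the acetal-bearing dienylketene F5 and the acetal-bearing cyclohexadienone F6 to the aryl acetal methyl (3R)-3-[3-(diethoxymethyl)-2-hydroxy-6-methoxy-5-(3-methylbut-2-enyl)-4-(triisopropylsilyloxy)phenyl]octanoate F7, which already carries the C4 carbon at C4a. Hydrolysis (PPTS, acetone/water, rt) returns to the route at 25, so that step 10 is no longer needed; any loss of ethanol from the o-hydroxyaryl acetal on heating converges on 25 as well.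

Step 9. The methoxy-stabilised cyclobutenone may open only at temperatures at which the siloxyalkyne rearranges to the silylketene, so that 20 forms with no partner left; acylation of the product phenol by 20 is a second drain. The fallback sets out from 15 and separates the two thermal events. Compound 15 is heated alone with 2-(trimethylsilyl)ethanol (toluene, 150 °C), which traps 20 as 1-methyl 7-[2-(trimethylsilyl)ethyl] (3R)-5-methoxy-6-(3-methylbut-2-enyl)-3-pentylhept-4-enedioate F8. Bu4NF and a pH 5 work-up give (5R)-3,7-dimethoxy-2-(3-methylbut-2-enyl)-7-oxo-5-pentylhept-3-enoic acid F9. 1-Chloro-N,N,2-trimethylprop-1-en-1-amine converts F9 under neutral conditions into methyl (3R)-7-chloro-5-methoxy-6-(3-methylbut-2-enyl)-7-oxo-3-pentylhept-4-enoate F10. Dehydrochlorination of F10 with Et3N at room temperature in the presence of 19 regenerates 20 at a temperature at which 19 is stable; after the [2+2] step the mixture is warmed to 80 °C to take 21 through 22 and 23, and the route is rejoined at 24.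

Step 16. Hydroxide may remove C3-H before the lactone is opened, which would epimerise the cis-chromanone to the trans isomer or open the pyranone ring by E1cB elimination. The fallback sets out from 31 and avoids hydroxide. Acid-catalysed alcoholysis with allyl alcohol (camphorsulfonic acid, rt) opens the activated aryl lactone to prop-2-enyl (3R)-3-[(2S,3R)-5-hydroxy-7-methoxy-2,3-dimethyl-8-(3-methylbut-2-enyl)-4-oxo-3,4-dihydro-2H-chromen-6-yl]octanoate F11 with the chelated C5-OH free. The allyl ester is then cleaved under neutral conditions with Pd(PPh3)4 and N-methylaniline in THF (π-allyl chemistry of zerovalent palladium), which returns to the route at 32.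

**Further compounds**

F1 | step 8 | lithium 3,3-diethoxyprop-1-yn-1-ide | CCOC(OCC)C#[C-].[Li+]
F2 | step 8 | lithium 3,3-diethoxyprop-1-yn-1-olate | CCOC(OCC)C#C[O-].[Li+]
F3 | step 8 | 3,3-diethoxy-1-(triisopropylsilyloxy)prop-1-yne | CCOC(OCC)C#CO[Si](C(C)C)(C(C)C)C(C)C
F4 | step 8 | methyl (3R)-3-{2-[3-(diethoxymethyl)-1-(3-methylbut-2-enyl)-4-oxo-2-(triisopropylsilyloxy)cyclobut-2-enyl]-2-methoxyethenyl}octanoate | CCCCC[C@H](CC(=O)OC)C=C(OC)C1(CC=C(C)C)C(=O)C(C(OCC)OCC)=C1O[Si](C(C)C)(C(C)C)C(C)C
F5 | step 8 | methyl (3R)-3-[5-(diethoxymethyl)-2-methoxy-3-(3-methylbut-2-enyl)-6-oxo-4-(triisopropylsilyloxy)hexa-1,3,5-trienyl]octanoate | CCCCC[C@H](CC(=O)OC)C=C(OC)C(CC=C(C)C)=C(O[Si](C(C)C)(C(C)C)C(C)C)C(C(OCC)OCC)=C=O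
F6 | step 8 | methyl (3R)-3-[5-(diethoxymethyl)-2-methoxy-3-(3-methylbut-2-enyl)-6-oxo-4-(triisopropylsilyloxy)cyclohexa-2,4-dienyl]octanoate | CCCCC[C@H](CC(=O)OC)C1C(=O)C(C(OCC)OCC)=C(O[Si](C(C)C)(C(C)C)C(C)C)C(CC=C(C)C)=C1OC
F7 | step 8 | methyl (3R)-3-[3-(diethoxymethyl)-2-hydroxy-6-methoxy-5-(3-methylbut-2-enyl)-4-(triisopropylsilyloxy)phenyl]octanoate | CCCCC[C@H](CC(=O)OC)c1c(O)c(C(OCC)OCC)c(O[Si](C(C)C)(C(C)C)C(C)C)c(CC=C(C)C)c1OC
F8 | step 9 | 1-methyl 7-[2-(trimethylsilyl)ethyl] (3R)-5-methoxy-6-(3-methylbut-2-enyl)-3-pentylhept-4-enedioate | CCCCC[C@H](CC(=O)OC)C=C(OC)C(CC=C(C)C)C(=O)OCC[Si](C)(C)C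
F9 | step 9 | (5R)-3,7-dimethoxy-2-(3-methylbut-2-enyl)-7-oxo-5-pentylhept-3-enoic acid | CCCCC[C@H](CC(=O)OC)C=C(OC)C(CC=C(C)C)C(=O)O
F10 | step 9 | methyl (3R)-7-chloro-5-methoxy-6-(3-methylbut-2-enyl)-7-oxo-3-pentylhept-4-enoate | CCCCC[C@H](CC(=O)OC)C=C(OC)C(CC=C(C)C)C(=O)Cl
F11 | step 16 | prop-2-enyl (3R)-3-[(2S,3R)-5-hydroxy-7-methoxy-2,3-dimethyl-8-(3-methylbut-2-enyl)-4-oxo-3,4-dihydro-2H-chromen-6-yl]octanoate | CCCCC[C@H](CC(=O)OCC=C)c1c(O)c2c(c(CC=C(C)C)c1OC)O[C@@H](C)[C@@H](C)C2=O
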